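**Retrosynthetic overview**
1. The last disconnection is the depside ester bond between the ring A carbonyl and the oxygen on C4 of ring B. It gives 2,4-dimethoxy-6-(2-oxoheptyl)benzoic acid and benzyl 4-hydroxy-2-methoxy-6-pentylbenzoate; the benzyl group masks the C1 carboxyl and is removed last.
2. The plan rests on ring B, where the carboxyl-bearing C1 lies between C2 (OMe) and C6 (pentyl). A carbon electrophile at C1 and a carbon nucleophile at C6 sit on adjacent ring atoms beside a methoxy group, which is the imprint of addition across the C1≡C6 bond of a 3-methoxybenzyne.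
3. The key disconnection cuts C6–pentyl and C1–CO2H together. It leads back to 1-fluoro-3-methoxy-5-(triisopropylsilyloxy)benzene, pentyllithium (base and nucleophile) and CO2; the silyl ether carries the future C4 oxygen.
4. In ring A the CH2–C(=O) bond of the 2-oxoheptyl chain is cut, back to the lateral dianion of 2,4-dimethoxy-6-methylbenzoic acid and the Weinreb amide of hexanoic acid.
5. No ring is formed at any stage, since both benzene rings are bought and only substituted. The order is ring B (steps 1–5), ring A side chain (steps 6–7), then union and debenzylation (steps 8–9).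

Key step: step 3

Remark on the chemistry: the target has no stereocentre and no double-bond geometry, so no stereocontrol is required and all SMILES carry no stereodescriptors.

Step 1
Reactants: 1 3-fluoro-5-methoxyphenol; 2 chlorotriisopropylsilane
Product: 3 1-fluoro-3-methoxy-5-(triisopropylsilyloxy)benzene
Conditions: 2 (1.1 equiv), imidazole (2.2 equiv), DMF, rt
Reagents that add atoms: chlorotriisopropylsilane (2), CC(C)[Si](Cl)(C(C)C)C(C)C
Why: Imidazole-promoted O-silylation of the only hydroxyl group gives a silyl ether that resists alkyllithium reagents and screens its two ortho C–H bonds in step 3.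

Step 2
Reactants: 4 1-bromopentane
Product: 5 pentyllithium (Et2O solution, titrated and used at once)
Conditions: Li metal (about 1% Na, 2.3 equiv), Et2O, −15 to −5 °C, Ar, slow addition of 4; filter
Reagents that add atoms: lithium metal, [Li]
Why: Direct reductive lithiation of a primary alkyl bromide with lithium metal is the classical route to n-alkyllithiums, and low temperature with slow addition holds back Wurtz coupling.

Step 3
Reactants: 3 1-fluoro-3-methoxy-5-(triisopropylsilyloxy)benzene; 5 pentyllithium (3.0 equiv); 6 carbon dioxide
Product: 11 2-methoxy-6-pentyl-4-(triisopropylsilyloxy)benzoic acid, via ortho-lithiated fluoroarene 7 (not isolated), via aryne 8 (not isolated), via pentylated aryllithium 9 (not isolated), via lithium benzoate 10 (not isolated)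
Conditions: 5 (3.0 equiv), THF/Et2O, −78 °C, 1.5 h; warm to −10 °C over 2 h; recool to −78 °C and cannulate into THF saturated with dry CO2 (large excess); 1 M HCl to pH 3
Reagents that add atoms: pentyllithium (5), [Li]CCCCC; carbon dioxide (6), O=C=O
Why: Pentyllithium first removes the ring proton of 3 that lies between F and OMe (directed ortho-metalation: this C–H is acidified by both neighbours and OMe binds lithium, whereas the two C–H bonds next to the silyloxy group are screened by the isopropyl groups), which gives 7 at −78 °C. On warming, 7 loses LiF and the aryne 8 is captured by a second pentyllithium at the aryne carbon remote from OMe, so that the C6–pentyl bond forms and lithium ends on C1 beside the σ-withdrawing, lithium-binding methoxy oxygen (9). The remote silyloxy group exerts only a weak opposite bias, which the adjacent methoxy group should override as it does in other 3,5-dialkoxybenzynes. Transfer of 9 into excess CO2 forms the C1–carboxyl bond (10) and acidification gives 11; the closest known reaction type is the one-pot addition of alkyllithium or Grignard reagents to 3-methoxybenzynes made from 3-haloanisoles, followed by a CO2 quench (three-component aryne coupling). No ring closes and no stereocentre arises, so the step needs only site selectivity in the lithiation and regioselectivity in the addition, both secured by the F/OMe pair and the bulk of the TIPS group. The surplus of 5 keeps the hindered aryllithiums 7 and 9 from competing for 8, and 9 cannot suffer O-to-C silyl migration because lithium stands para to the silyloxy group.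

Step 4
Reactants: 11 2-methoxy-6-pentyl-4-(triisopropylsilyloxy)benzoic acid; 12 benzyl bromide
Product: 13 benzyl 2-methoxy-6-pentyl-4-(triisopropylsilyloxy)benzoate
Conditions: 12 (1.2 equiv), KHCO3 (2 equiv), DMF, rt
Reagents that add atoms: benzyl bromide (12), BrCc1ccccc1
Why: O-alkylation of the carboxylate (SN2 at benzyl bromide) bypasses the steric block around the di-ortho-substituted carbonyl carbon, and KHCO3 is too weak a base to disturb the aryl TIPS ether.

Step 5
Reactants: 13 benzyl 2-methoxy-6-pentyl-4-(triisopropylsilyloxy)benzoate
Product: 14 benzyl 4-hydroxy-2-methoxy-6-pentylbenzoate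
Conditions: Bu4NF (1.1 equiv), AcOH (1.1 equiv), THF, 0 °C
Reagents that add atoms: none
Why: Fluoride-mediated cleavage of the aryl silyl ether, driven by the strong Si–F bond, frees the C4 phenol, and the acetic acid buffer keeps the phenoxide from attacking the benzyl ester.

Step 6
Reactants: 15 hexanoyl chloride; 16 N,O-dimethylhydroxylamine hydrochloride
Product: 17 N-methoxy-N-methylhexanamide
Conditions: 16 (1.1 equiv), Et3N (2.2 equiv), CH2Cl2, 0 °C to rt
Reagents that add atoms: N,O-dimethylhydroxylamine hydrochloride (16), CNOC.Cl
Why: N-acylation of the amine by the acid chloride (Weinreb amide formation) is fast and clean, with one equivalent of Et3N freeing the amine from its salt and one taking up HCl.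

Step 7
Reactants: 18 2,4-dimethoxy-6-methylbenzoic acid; 17 N-methoxy-N-methylhexanamide
Product: 21 2,4-dimethoxy-6-(2-oxoheptyl)benzoic acid, via dilithiated toluic acid 19 (not isolated), via tetrahedral adduct 20 (not isolated)
Conditions: LiN(iPr)2 (LDA, 2.3 equiv), THF, −78 to 0 °C, 30 min; recool to −78 °C, 17 (1.1 equiv), −78 to −40 °C; cold 1 M HCl to pH 3 at 0 °C, acid–base extraction kept cold
Reagents that add atoms: N-methoxy-N-methylhexanamide (17), CCCCCC(=O)N(C)OC; LiN(iPr)2, [Li]N(C(C)C)C(C)C (lithium only in 19 and 20)
Why: Lateral lithiation of the o-toluic acid gives the carboxylate-stabilised benzylic dianion 19, whose acylation by the Weinreb amide halts at the chelated tetrahedral adduct 20, so that the ketone appears only in the cold acidic quench and over-addition is excluded.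

Step 8
Reactants: 21 2,4-dimethoxy-6-(2-oxoheptyl)benzoic acid; 14 benzyl 4-hydroxy-2-methoxy-6-pentylbenzoate
Product: 23 benzyl 4-[2,4-dimethoxy-6-(2-oxoheptyl)benzoyloxy]-2-methoxy-6-pentylbenzoate, via mixed trifluoroacetic anhydride 22 (not isolated)
Conditions: 21 (1.2 equiv) and 14 premixed, (CF3CO)2O (4 equiv), toluene, 0 °C to rt
Reagents that add atoms: trifluoroacetic anhydride, O=C(OC(=O)C(F)(F)F)C(F)(F)F (its atoms appear only in 22)
Why: Mixed-anhydride esterification, the classical depside coupling, turns the electron-rich hindered acid into the acylium-like donor 22, which acylates the only free hydroxyl of 14, and the phenol is present from the start so that its capture competes with attack of the side-chain ketone on the activated carboxyl.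

Step 9
Reactants: 23 benzyl 4-[2,4-dimethoxy-6-(2-oxoheptyl)benzoyloxy]-2-methoxy-6-pentylbenzoate
Product: 24 4-[2,4-dimethoxy-6-(2-oxoheptyl)benzoyloxy]-2-methoxy-6-pentylbenzoic acid (target)
Conditions: H2 (1 atm), 10% Pd/C, EtOAc, rt
Reagents that add atoms: none
Why: Catalytic hydrogenolysis of the benzylic C–O bond frees the C1 carboxyl under neutral conditions that leave the aryl ester, the non-conjugated ketone and the three methyl ethers untouched.

**Compound list**
1 | 3-fluoro-5-methoxyphenol | COc1cc(O)cc(F)c1 | starting material
2 | chlorotriisopropylsilane | CC(C)[Si](Cl)(C(C)C)C(C)C | starting material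
3 | 1-fluoro-3-methoxy-5-(triisopropylsilyloxy)benzene | COc1cc(F)cc(O[Si](C(C)C)(C(C)C)C(C)C)c1 | intermediate
4 | 1-bromopentane | CCCCCBr | starting material
5 | pentyllithium | [Li]CCCCC | intermediate
6 | carbon dioxide | O=C=O | starting material
7 | 2-fluoro-6-methoxy-4-(triisopropylsilyloxy)phenyllithium | [Li]c1c(F)cc(O[Si](C(C)C)(C(C)C)C(C)C)cc1OC | intermediate
8 | 3-methoxy-5-(triisopropylsilyloxy)benzyne (1,2-didehydrobenzene, triple bond next to the OMe-bearing carbon) | COC1=CC(O[Si](C(C)C)(C(C)C)C(C)C)=CC#C1 | intermediate
9 | 2-methoxy-6-pentyl-4-(triisopropylsilyloxy)phenyllithium | [Li]c1c(CCCCC)cc(O[Si](C(C)C)(C(C)C)C(C)C)cc1OC | intermediate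
10 | lithium 2-methoxy-6-pentyl-4-(triisopropylsilyloxy)benzoate | CCCCCc1cc(O[Si](C(C)C)(C(C)C)C(C)C)cc(OC)c1C(=O)[O-].[Li+] | intermediate
11 | 2-methoxy-6-pentyl-4-(triisopropylsilyloxy)benzoic acid | CCCCCc1cc(O[Si](C(C)C)(C(C)C)C(C)C)cc(OC)c1C(=O)O | intermediate
12 | benzyl bromide | BrCc1ccccc1 | starting material
13 | benzyl 2-methoxy-6-pentyl-4-(triisopropylsilyloxy)benzoate | CCCCCc1cc(O[Si](C(C)C)(C(C)C)C(C)C)cc(OC)c1C(=O)OCc1ccccc1 | intermediate
14 | benzyl 4-hydroxy-2-methoxy-6-pentylbenzoate | CCCCCc1cc(O)cc(OC)c1C(=O)OCc1ccccc1 | intermediate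
15 | hexanoyl chloride | CCCCCC(=O)Cl | starting material
16 | N,O-dimethylhydroxylamine hydrochloride | CNOC.Cl | starting material
17 | N-methoxy-N-methylhexanamide | CCCCCC(=O)N(C)OC | intermediate
18 | 2,4-dimethoxy-6-methylbenzoic acid | Cc1cc(OC)cc(OC)c1C(=O)O | starting material
19 | lithium 2-(lithiomethyl)-4,6-dimethoxybenzoate (lateral dianion) | [Li]Cc1cc(OC)cc(OC)c1C(=O)O[Li] | intermediate
20 | dilithium salt of 2-{2-hydroxy-2-[methoxy(methyl)amino]heptyl}-4,6-dimethoxybenzoic acid (tetrahedral adduct, transient racemic centre) | CCCCCC(O[Li])(N(C)OC)Cc1cc(OC)cc(OC)c1C(=O)O[Li] | intermediate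
21 | 2,4-dimethoxy-6-(2-oxoheptyl)benzoic acid | CCCCCC(=O)Cc1cc(OC)cc(OC)c1C(=O)O | intermediate
22 | 2,4-dimethoxy-6-(2-oxoheptyl)benzoic trifluoroacetic anhydride | CCCCCC(=O)Cc1cc(OC)cc(OC)c1C(=O)OC(=O)C(F)(F)F | intermediate
23 | benzyl 4-[2,4-dimethoxy-6-(2-oxoheptyl)benzoyloxy]-2-methoxy-6-pentylbenzoate | CCCCCC(=O)Cc1cc(OC)cc(OC)c1C(=O)Oc1cc(CCCCC)c(C(=O)OCc2ccccc2)c(OC)c1 | intermediate
24 | 4-[2,4-dimethoxy-6-(2-oxoheptyl)benzoyloxy]-2-methoxy-6-pentylbenzoic acid | CCCCCC(=O)Cc1cc(OC)cc(OC)c1C(=O)Oc1cc(CCCCC)c(C(=O)O)c(OC)c1 | target

Total step count: 9.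
Longest linear sequence: 6 steps (1, 3, 4, 5, 8, 9). The branch that starts with step 2 is equally long, and the ring A branch 6, 7, 8, 9 has 4 steps.

**Steps most likely to fail**

**Step 3 (key step).** Several processes could erode it:
- lithiation at a C–H next to the silyloxy group;
- capture of the aryne by the aryllithiums instead of pentyllithium, which would build up biaryls;
- protonation of the product aryllithium by the solvent before carboxylation;
- addition of surplus alkyllithium to the lithium carboxylate. The surplus reagent is also carboxylated and must be separated from the product.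

The fallback replaces elimination–addition by addition–elimination, sets out from 3 and returns at 11.
- Lithiation of 3 with 5 (1.05 equiv, THF) is held at −78 °C so that LiF is not lost. Aryllithium 7 is then carboxylated with 6 to give 2-fluoro-6-methoxy-4-(triisopropylsilyloxy)benzoic acid F1.
- Treatment of this acid with 5 (2.3 equiv, THF, −78 to 0 °C) should first form the lithium carboxylate. It should then replace the ortho fluoride by pentyl through carboxylate-assisted nucleophilic aromatic substitution, a known reaction of unprotected 2-fluorobenzoic acids with alkyllithium and Grignard reagents.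
- Acidification gives 11.

**Step 8.** Intramolecular O-acylation of the side-chain ketone (enol-lactonisation of the activated acid) may outrun the slow intermolecular acylation of the phenol at the hindered carbonyl.

The fallback masks the ketone before the carboxyl is activated, sets out from 21 and returns at 23.
- Acid 21 is alkylated (MeI, KHCO3, DMF, rt) to methyl 2,4-dimethoxy-6-(2-oxoheptyl)benzoate F2.
- Aprotic Noyori ketalisation (1,2-bis(trimethylsilyloxy)ethane, cat. TMSOTf, CH2Cl2, −78 to −20 °C) gives methyl 2,4-dimethoxy-6-[(2-pentyl-1,3-dioxolan-2-yl)methyl]benzoate F3.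
- Saponification (KOH, aqueous DMSO, 90 °C, then citric acid to pH 5 at 0 °C) gives 2,4-dimethoxy-6-[(2-pentyl-1,3-dioxolan-2-yl)methyl]benzoic acid F4, which is used at once.
- Steglich esterification of this acid with 14 (EDC·HCl, DMAP, CH2Cl2, rt) gives benzyl 4-{2,4-dimethoxy-6-[(2-pentyl-1,3-dioxolan-2-yl)methyl]benzoyloxy}-2-methoxy-6-pentylbenzoate F5.
- Mild hydrolysis of the ketal (1 M HCl, THF, rt) gives 23.

**Step 7.** Proton transfer from the α-CH2 of the enolisable amide to the strongly basic benzylic anion would return both partners. Cyclodehydration of the keto acid could also set in during the acidic work-up.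

The fallback uses a non-enolisable electrophile and builds the ketone by acylation–decarboxylation. It sets out from 18 and returns at 21.
- Dianion 19, made from 18 as in step 7, is trapped with 6 to give 2-(carboxymethyl)-4,6-dimethoxybenzoic acid F6.
- This diacid is heated neat with 15 (about 200 °C), the classical homophthalic acid condensation, to give 6,8-dimethoxy-3-pentylisocoumarin F7.
- Opening of the enol lactone (KOH, aqueous EtOH, reflux) and cold acidification give 21.

Further compounds
F1 | step 3 | 2-fluoro-6-methoxy-4-(triisopropylsilyloxy)benzoic acid | COc1cc(O[Si](C(C)C)(C(C)C)C(C)C)cc(F)c1C(=O)O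
F2 | step 8 | methyl 2,4-dimethoxy-6-(2-oxoheptyl)benzoate | CCCCCC(=O)Cc1cc(OC)cc(OC)c1C(=O)OC
F3 | step 8 | methyl 2,4-dimethoxy-6-[(2-pentyl-1,3-dioxolan-2-yl)methyl]benzoate | CCCCCC1(Cc2cc(OC)cc(OC)c2C(=O)OC)OCCO1
F4 | step 8 | 2,4-dimethoxy-6-[(2-pentyl-1,3-dioxolan-2-yl)methyl]benzoic acid | CCCCCC1(Cc2cc(OC)cc(OC)c2C(=O)O)OCCO1
F5 | step 8 | benzyl 4-{2,4-dimethoxy-6-[(2-pentyl-1,3-dioxolan-2-yl)methyl]benzoyloxy}-2-methoxy-6-pentylbenzoate | CCCCCC1(Cc2cc(OC)cc(OC)c2C(=O)Oc2cc(CCCCC)c(C(=O)OCc3ccccc3)c(OC)c2)OCCO1
F6 | step 7 | 2-(carboxymethyl)-4,6-dimethoxybenzoic acid | COc1cc(CC(=O)O)c(C(=O)O)c(OC)c1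
F7 | step 7 | 6,8-dimethoxy-3-pentylisocoumarin | CCCCCc1cc2cc(OC)cc(OC)c2c(=O)o1
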